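## Retrosynthetic overview

- Feature: the ether oxygen on C8 of ring A of unit 1 lies between C7–OH and C8a–O1 and is bonded to C4' of ring B of unit 2, a plain 1,4-disubstituted benzene. Ring B is therefore built around this oxygen instead of being coupled to it.
- Unit 1, ring C (O1–C2 and C4–C4a): from the 2-aryloxy-5-methoxyresorcinol 17 and β-ketoester 18. The C5 oxygen is carried as a methyl ether, which blocks the 6-aryloxy closure and is cleaved last.
- Unit 2, ring C: from methyl 4-aryloxybenzoate 12 and acetophenone 13 by Claisen condensation and cyclodehydration.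
- Unit 2, ring B: from aryl ethynyl ether 9 and methyl coumalate 10 by [4+2] cycloaddition and loss of CO2; 9 comes from phenol 5 and 5-methoxyresorcinol 1.
- Ring order: ring A of unit 1 (bought) → ring B of unit 2 → ring C of unit 2 (its ring A bought with 13) → ring C of unit 1 (its ring B bought with 18).

Key step: step 5

Remark on the chemistry: the target has no stereocentre. The oxygen para to the ether link is protected as a methyl ether (commercial 5-methoxyresorcinol) because a methyl ether is expected to tolerate butyllithium and the 250 °C ring closure better than a benzyl ether, and a 5-methoxy group peri to the flavone carbonyl can be cleaved selectively at the end.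

## Route

Step 1
Reactants: 1 5-methoxyresorcinol
Product: 2 1-methoxy-3,5-bis(methoxymethoxy)benzene
Conditions: NaH (2.4 equiv), MOMCl (2.4 equiv), DMF, 0 °C → rt
Reagents that add atoms: chloromethyl methyl ether, COCCl
Why: Williamson-type O-alkylation of both phenoxides by the reactive α-chloro ether should give the bis-MOM ether, the methyl ether being inert.

Step 2
Reactants: 2 1-methoxy-3,5-bis(methoxymethoxy)benzene
Product: 5 4-methoxy-2,6-bis(methoxymethoxy)phenol, via aryllithium 3 (not isolated), via dimethyl arylboronate 4 (not isolated)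
Conditions: n-BuLi, THF, 0 °C; B(OMe)3, −78 °C → rt; 30% aq H2O2, 0 °C → rt
Reagents that add atoms: hydrogen peroxide, OO
Why: Directed ortho-metalation should occur at the carbon flanked by both MOM ethers (cooperative lithium coordination, MOM being a stronger director than methoxy), and borylation followed by oxidative 1,2-migration of the aryl group from boron to oxygen turns the C–Li bond into the phenol.

Step 3
Reactants: 5 4-methoxy-2,6-bis(methoxymethoxy)phenol
Product: 6 2-{[(E)-1,2-dichloroethenyl]oxy}-5-methoxy-1,3-bis(methoxymethoxy)benzene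
Conditions: Cl2C=CHCl (1.5 equiv), K2CO3, DMF, 70 °C, Ar
Reagents that add atoms: trichloroethylene, ClC=C(Cl)Cl
Why: Base-induced dehydrochlorination of trichloroethylene gives dichloroacetylene, to which the phenoxide adds in anti fashion (nucleophilic addition to a haloalkyne, the standard dichlorovinyl ether synthesis), setting the E geometry; the small linear electrophile should tolerate the two ortho substituents.

Step 4
Reactants: 6 2-{[(E)-1,2-dichloroethenyl]oxy}-5-methoxy-1,3-bis(methoxymethoxy)benzene
Product: 9 2-(ethynyloxy)-5-methoxy-1,3-bis(methoxymethoxy)benzene, via chloroethynyl ether 7 (not isolated), via lithium acetylide 8 (not isolated)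
Conditions: n-BuLi (2.3 equiv), Et2O, −78 → −40 °C; H2O, −78 °C; used at once
Reagents that add atoms: none
Why: Dehydrochlorination to the chloroalkyne, lithium–chlorine exchange and protonation of the acetylide is the established route from dichlorovinyl ethers to ynol ethers, and at −78 °C it should outrun any ring lithiation.

Step 5
Reactants: 9 2-(ethynyloxy)-5-methoxy-1,3-bis(methoxymethoxy)benzene; 10 methyl coumalate
Product: 12 methyl 4-[4-methoxy-2,6-bis(methoxymethoxy)phenoxy]benzoate, via bridged lactone adduct 11 (not isolated)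
Conditions: 10 (2 equiv), toluene, 110–130 °C, sealed tube, Ar
Reagents that add atoms: none
Why: The electron-poor 2-pyranone 10 serves as the 4π partner (C3=C4–C5=C6) and the electron-rich alkynyl ether 9 as the 2π partner in a Diels–Alder reaction with inverse electron demand, giving the bridged lactone 11, which should expel CO2 by retro-[4+2] at the same temperature and so give the benzene ring without any oxidant. The closest known reaction type is the cycloaddition–decarboxylation of methyl coumalate with alkynes, enol ethers and ketene acetals to para-substituted benzoates, 9 being a new member of the alkyne class. Ring B of unit 2 is closed by intermolecular [4+2] cycloaddition, the bond from the terminal alkyne carbon to C6 of the pyranone becoming C2'–C3' and the bond from the oxygen-bearing alkyne carbon to C3 becoming C4'–C5'. The two bridgehead stereocentres of 11 vanish with CO2, so nothing stereochemical has to be controlled. The step needs para over meta orientation, which the polarisation of both partners should secure: the unsubstituted alkyne carbon is the nucleophilic β-carbon of the ynol ether and bonds to C6, the most electron-poor diene terminus (β to the ester, δ to the lactone carbonyl), leaving the aryloxy carbon para to the ester. The doubly ortho-flanked oxygen already sits on the sp carbon, so no C–O bond is made at the hindered site, and the aryl group has no β-hydrogen for retro-ene loss of ketene on heating.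

Step 6
Reactants: 12 methyl 4-[4-methoxy-2,6-bis(methoxymethoxy)phenoxy]benzoate; 13 2',6'-dihydroxy-4'-methoxyacetophenone
Product: 15 1-(2,6-dihydroxy-4-methoxyphenyl)-3-{4-[4-methoxy-2,6-bis(methoxymethoxy)phenoxy]phenyl}propane-1,3-dione, via trilithium trianion 14 (not isolated)
Conditions: 13 (1.5 equiv), LiN(SiMe3)2 (4 equiv per 13), THF, −78 → 0 °C; then 12, −78 °C → rt; cold 1 M HCl to pH 4
Reagents that add atoms: none
Why: Crossed Claisen condensation: the enolate carbon of the acetophenone polyanion is its most nucleophilic site and should acylate on the non-enolisable methyl ester, the reaction being driven by deprotonation of the β-diketone; MOM and methyl ethers are stable to the base.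

Step 7
Reactants: 15 1-(2,6-dihydroxy-4-methoxyphenyl)-3-{4-[4-methoxy-2,6-bis(methoxymethoxy)phenoxy]phenyl}propane-1,3-dione
Product: 17 2-[4-(2,6-dihydroxy-4-methoxyphenoxy)phenyl]-5-hydroxy-7-methoxy-4H-chromen-4-one, via bis-MOM flavone 16 (not isolated)
Conditions: conc. HCl, MeOH–THF, 65 °C
Reagents that add atoms: none
Why: Acid-catalysed cyclodehydration of the o-hydroxyaryl β-diketone (hemiketal formation, then loss of water; either of the two equivalent hydroxyls gives the same 5-hydroxy-7-methoxyflavone) and transacetalisation of both MOM ethers to methanol should take place in the same pot.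

Step 8
Reactants: 17 2-[4-(2,6-dihydroxy-4-methoxyphenoxy)phenyl]-5-hydroxy-7-methoxy-4H-chromen-4-one; 18 ethyl 4-methoxybenzoylacetate
Product: 20 7-hydroxy-8-[4-(5-hydroxy-7-methoxy-4-oxo-4H-chromen-2-yl)phenoxy]-5-methoxy-2-(4-methoxyphenyl)-4H-chromen-4-one, via 1,3-diketone 19 (not isolated)
Conditions: 18 (3 equiv), Ph2O, 240–250 °C, Ar, EtOH distilled off
Reagents that add atoms: none
Why: Mentzer thermal chromone synthesis: the β-ketoester loses ethanol and C-acylates the phloroglucinol-type ring at either of its two equivalent free carbons, and only the hydroxyl next to that carbon (the other neighbour is the methyl ether) can then cyclodehydrate onto the aryl ketone, so only the 8-aryloxy flavone should form.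

Step 9
Reactants: 20 7-hydroxy-8-[4-(5-hydroxy-7-methoxy-4-oxo-4H-chromen-2-yl)phenoxy]-5-methoxy-2-(4-methoxyphenyl)-4H-chromen-4-one
Product: 21 5,7-dihydroxy-8-[4-(5-hydroxy-7-methoxy-4-oxo-4H-chromen-2-yl)phenoxy]-2-(4-methoxyphenyl)-4H-chromen-4-one (CNP0124888.0)
Conditions: BCl3 (1 M in CH2Cl2, 4 equiv), CH2Cl2, −78 → 0 °C; then MeOH, aq HCl, rt
Reagents that add atoms: none
Why: Chelation-directed Lewis acid ether cleavage: boron bridges the C4 carbonyl and the peri 5-methoxy oxygen of unit 1 and chloride removes that methyl group by SN2, whereas the 7-methoxy group of unit 2 and the 4'-methoxy group of unit 1 have no neighbouring carbonyl and should stay.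

## Compound list

1 | 5-methoxyresorcinol (5-methoxybenzene-1,3-diol) | COc1cc(O)cc(O)c1 | starting material
2 | 1-methoxy-3,5-bis(methoxymethoxy)benzene | COCOc1cc(OC)cc(OCOC)c1 | intermediate
3 | [4-methoxy-2,6-bis(methoxymethoxy)phenyl]lithium (formed in the flask) | [Li]c1c(OCOC)cc(OC)cc1OCOC | intermediate
4 | dimethyl [4-methoxy-2,6-bis(methoxymethoxy)phenyl]boronate (formed in the flask) | COB(OC)c1c(OCOC)cc(OC)cc1OCOC | intermediate
5 | 4-methoxy-2,6-bis(methoxymethoxy)phenol | COCOc1cc(OC)cc(OCOC)c1O | intermediate
6 | 2-{[(E)-1,2-dichloroethenyl]oxy}-5-methoxy-1,3-bis(methoxymethoxy)benzene | Cl/C=C(/Cl)Oc1c(OCOC)cc(OC)cc1OCOC | intermediate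
7 | 2-[(chloroethynyl)oxy]-5-methoxy-1,3-bis(methoxymethoxy)benzene (formed in the flask) | ClC#COc1c(OCOC)cc(OC)cc1OCOC | intermediate
8 | {[4-methoxy-2,6-bis(methoxymethoxy)phenoxy]ethynyl}lithium (formed in the flask) | [Li]C#COc1c(OCOC)cc(OC)cc1OCOC | intermediate
9 | 2-(ethynyloxy)-5-methoxy-1,3-bis(methoxymethoxy)benzene | C#COc1c(OCOC)cc(OC)cc1OCOC | intermediate
10 | methyl coumalate (methyl 2-oxo-2H-pyran-5-carboxylate) | COC(=O)c1ccc(=O)oc1 | starting material
11 | methyl 8-[4-methoxy-2,6-bis(methoxymethoxy)phenoxy]-3-oxo-2-oxabicyclo[2.2.2]octa-5,7-diene-6-carboxylate (racemic, one enantiomer drawn; formed in the flask) | O=C1O[C@H]2C=C(Oc3c(OCOC)cc(OC)cc3OCOC)[C@@H]1C=C2C(=O)OC | intermediate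
12 | methyl 4-[4-methoxy-2,6-bis(methoxymethoxy)phenoxy]benzoate | COC(=O)c1ccc(Oc2c(OCOC)cc(OC)cc2OCOC)cc1 | intermediate
13 | 2',6'-dihydroxy-4'-methoxyacetophenone | CC(=O)c1c(O)cc(OC)cc1O | starting material
14 | trilithium 5-methoxy-2-(1-oxidoethenyl)benzene-1,3-diolate (formed in the flask) | [Li+].[Li+].[Li+].C=C([O-])c1c([O-])cc(OC)cc1[O-] | intermediate
15 | 1-(2,6-dihydroxy-4-methoxyphenyl)-3-{4-[4-methoxy-2,6-bis(methoxymethoxy)phenoxy]phenyl}propane-1,3-dione | COc1cc(O)c(C(=O)CC(=O)c2ccc(Oc3c(OCOC)cc(OC)cc3OCOC)cc2)c(O)c1 | intermediate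
16 | 5-hydroxy-7-methoxy-2-{4-[4-methoxy-2,6-bis(methoxymethoxy)phenoxy]phenyl}-4H-chromen-4-one (formed in the flask) | COCOc1cc(OC)cc(OCOC)c1Oc1ccc(-c2cc(=O)c3c(O)cc(OC)cc3o2)cc1 | intermediate
17 | 2-[4-(2,6-dihydroxy-4-methoxyphenoxy)phenyl]-5-hydroxy-7-methoxy-4H-chromen-4-one | COc1cc(O)c(Oc2ccc(-c3cc(=O)c4c(O)cc(OC)cc4o3)cc2)c(O)c1 | intermediate
18 | ethyl 4-methoxybenzoylacetate (ethyl 3-(4-methoxyphenyl)-3-oxopropanoate) | CCOC(=O)CC(=O)c1ccc(OC)cc1 | starting material
19 | 1-{2,4-dihydroxy-3-[4-(5-hydroxy-7-methoxy-4-oxo-4H-chromen-2-yl)phenoxy]-6-methoxyphenyl}-3-(4-methoxyphenyl)propane-1,3-dione (formed in the flask) | COc1ccc(C(=O)CC(=O)c2c(OC)cc(O)c(Oc3ccc(-c4cc(=O)c5c(O)cc(OC)cc5o4)cc3)c2O)cc1 | intermediate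
20 | 7-hydroxy-8-[4-(5-hydroxy-7-methoxy-4-oxo-4H-chromen-2-yl)phenoxy]-5-methoxy-2-(4-methoxyphenyl)-4H-chromen-4-one | COc1ccc(-c2cc(=O)c3c(OC)cc(O)c(Oc4ccc(-c5cc(=O)c6c(O)cc(OC)cc6o5)cc4)c3o2)cc1 | intermediate
21 | 5,7-dihydroxy-8-[4-(5-hydroxy-7-methoxy-4-oxo-4H-chromen-2-yl)phenoxy]-2-(4-methoxyphenyl)-4H-chromen-4-one | COc1ccc(-c2cc(=O)c3c(O)cc(O)c(Oc4ccc(-c5cc(=O)c6c(O)cc(OC)cc6o5)cc4)c3o2)cc1 | target

## Step count and risks

Total step count: 9. Longest linear sequence: 9 steps (1 → 21); the partners 10, 13 and 18 are bought.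

Steps most likely to fail:

1. Step 5 (key cycloaddition). The ynol ether may be consumed by oligomerisation or by hydration through traces of acid or water before it cycloadds, or regiocontrol may erode so that a meta isomer forms as well. Fallback: set out from phenol 5 and make the diaryl ether by O-arylation instead of ring construction. The potassium phenoxide of 5 (KOt-Bu, THF, 0 °C) is treated with bis[4-(methoxycarbonyl)phenyl]iodonium trifluoromethanesulfonate at 40 °C; this metal-free aryl transfer from a diaryliodonium salt is known to tolerate 2,6-disubstituted phenols. It should give benzoate 12 directly, so the route is rejoined at 12 and steps 3 and 4 fall away; no compound outside the list is made.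

2. Step 8 (thermal closure of unit 1). At 240–250 °C the ketoester may self-condense or acylate oxygen faster than it acylates the ring carbon, and the large polyphenol may degrade. Fallback: build the same ring stepwise from 17. Friedel–Crafts C-acetylation (AcOH, BF3·OEt2, 80 °C) at the one kind of free ring carbon should give 2-[4-(3-acetyl-2,6-dihydroxy-4-methoxyphenoxy)phenyl]-5-hydroxy-7-methoxy-4H-chromen-4-one F1. Its lithium polyanion (LiN(SiMe3)2 in excess, THF, −78 °C) is C-aroylated with 4-methoxybenzoyl chloride to give diketone 19, here isolated. The route is rejoined at 19, which is closed to 20 with catalytic H2SO4 in AcOH at 95 °C.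

3. Step 6 (Claisen condensation). The aggregated, poorly soluble trianion may attack the electron-rich aryloxybenzoate too slowly, leaving ester unchanged. Fallback: move the acyl group intramolecularly, starting from 12. Saponification (LiOH, THF–MeOH–H2O) gives 4-[4-methoxy-2,6-bis(methoxymethoxy)phenoxy]benzoic acid F2. Carbodiimide esterification (EDC·HCl, DMAP, CH2Cl2) with one of the two equivalent hydroxyls of 13 gives 2-acetyl-3-hydroxy-5-methoxyphenyl 4-[4-methoxy-2,6-bis(methoxymethoxy)phenoxy]benzoate F3. Baker–Venkataraman rearrangement (KOH, pyridine, 50 °C) shifts the aroyl group from oxygen to the acetyl carbon and rejoins the route at 15.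

Further compounds
F0 | step 5 | none | none
F1 | step 8 | 2-[4-(3-acetyl-2,6-dihydroxy-4-methoxyphenoxy)phenyl]-5-hydroxy-7-methoxy-4H-chromen-4-one | CC(=O)c1c(OC)cc(O)c(Oc2ccc(-c3cc(=O)c4c(O)cc(OC)cc4o3)cc2)c1O
F2 | step 6 | 4-[4-methoxy-2,6-bis(methoxymethoxy)phenoxy]benzoic acid | OC(=O)c1ccc(Oc2c(OCOC)cc(OC)cc2OCOC)cc1
F3 | step 6 | 2-acetyl-3-hydroxy-5-methoxyphenyl 4-[4-methoxy-2,6-bis(methoxymethoxy)phenoxy]benzoate | CC(=O)c1c(O)cc(OC)cc1OC(=O)c1ccc(Oc2c(OCOC)cc(OC)cc2OCOC)cc1
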